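**Retrosynthetic overview**
- The target comes from hydrogenating a 6'-alkynyl, 4'-O-benzyl isoflavone. The rigid butynol arm is the masked 3-hydroxy-3-methylbutyl chain. It keeps the tertiary OH away from ring B during oxidation and leaves C1' unhindered.
- Key disconnection: C3–C1', together with O1–C2. The alpha-carbon of an o-hydroxyaryl enaminone attacks ring B used with reversed polarity, as a quinone monoketal. This is a phenoxenium/enolonium equivalent, electrophilic at the CH alpha to its C=O, which is the normally nucleophilic ortho carbon of the phenol.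
- The quinone monoketal comes from a double PhI(OAc)2/MeOH oxidation of a 3,5-disubstituted phenol. One operation installs the 5'-OMe and reverses the polarity.
- The phenol comes from 5-bromoresorcinol by mono-benzylation and Sonogashira coupling. The enaminone comes from 2,4-dihydroxyacetophenone and DMF-DMA.
- Ring order: rings A and B are bought. Ring B is dearomatised and then rearomatised in the key step. Ring C is the only ring built, and it closes last, in the same flask.

Assumption: the target SMILES carries no stereocentre and no fixed axis (rotation about C3–C1' is taken as free), so the compound is treated as achiral and needs no stereocontrol.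

**Step 1**
Reactants: 1 5-bromoresorcinol
Product: 2 3-(benzyloxy)-5-bromophenol
Conditions: BnBr (0.95 equiv), K2CO3 (1.0 equiv), acetone, reflux
Reagents that add atoms: benzyl bromide, BrCc1ccccc1
Why: Williamson ether synthesis on two equivalent phenols gives the mono-ether statistically (about half), and it is separated by chromatography from the bis-ether and from recovered, recyclable 1.

**Step 2**
Reactants: 2 3-(benzyloxy)-5-bromophenol; 3 2-methylbut-3-yn-2-ol
Product: 4 3-(benzyloxy)-5-(3-hydroxy-3-methylbut-1-yn-1-yl)phenol
Conditions: PdCl2(PPh3)2 (3 mol %), CuI (5 mol %), Et3N–DMF, 80 °C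
Reagents that add atoms: none
Why: Sonogashira coupling (oxidative addition of the aryl bromide to zerovalent palladium, then transfer of the copper acetylide) tolerates the free phenol and the tertiary alcohol, and both oxygens are meta to the alkyne so no benzofuran can form.

**Step 3**
Reactants: 4 3-(benzyloxy)-5-(3-hydroxy-3-methylbut-1-yn-1-yl)phenol
Product: 6 3-(benzyloxy)-5-(3-hydroxy-3-methylbut-1-yn-1-yl)-4,4-dimethoxycyclohexa-2,5-dien-1-one, via methoxyphenol 5 (not isolated)
Conditions: PhI(OAc)2 (2.2 equiv), MeOH, 0 °C to rt
Reagents that add atoms: methanol, CO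
Why: Trivalent-iodine oxidative dearomatisation of a para-unsubstituted phenol traps methanol at the free para carbon to give 5, which is more electron-rich and is oxidised again to the quinone dimethyl monoketal; the linear alkyne prevents the tertiary OH from reaching that carbon, and no stereocentre is formed.

**Step 4**
Reactants: 6 3-(benzyloxy)-5-(3-hydroxy-3-methylbut-1-yn-1-yl)-4,4-dimethoxycyclohexa-2,5-dien-1-one; 7 2,4-dihydroxyacetophenone
Product: 9 3-[4-(benzyloxy)-2-hydroxy-6-(3-hydroxy-3-methylbut-1-yn-1-yl)-5-methoxyphenyl]-7-hydroxy-4H-chromen-4-one, via enaminone 8 (not isolated)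
Conditions: 7 (1.5 equiv), DMF-DMA (1.8 equiv), toluene, 80 °C; evaporate; 6 (1.0 equiv), C6F5CO2H (2.0 equiv), dry HFIP, 0 °C to rt
Reagents that add atoms: N,N-dimethylformamide dimethyl acetal, COC(OC)N(C)C
Why: Proposed new method: standard condensation gives enaminone 8, nucleophilic at its alpha-carbon; in HFIP the fluorinated acid ionises one methoxy group of 6 to an O-methylquinonium (4-methoxyphenoxenium) ion, an enolonium equivalent electrophilic at the CH alpha to its C=O; the other alpha-CH is deactivated by the benzyloxy donor (vinylogous ester) and both beta-carbons are fully substituted, so 8 should attack next to the slim alkynyl group; the resulting iminium carbon is trapped by the chelated ring A phenol while ring B is still a dienone without OH, and loss of HNMe2 plus dienone–phenol tautomerisation give the 2'-hydroxy-5'-methoxyisoflavone; the acid is stoichiometric because the amine released would neutralise a catalytic amount; the closest known reaction types are acid-promoted alpha-substitution of quinone monoacetals by carbon nucleophiles in HFIP, Nenitzescu-type C–C bond formation between enaminones and quinones, and electrophile-triggered annulation of enaminones to 3-substituted chromones; no stereocentre is formed.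

**Step 5**
Reactants: 9 3-[4-(benzyloxy)-2-hydroxy-6-(3-hydroxy-3-methylbut-1-yn-1-yl)-5-methoxyphenyl]-7-hydroxy-4H-chromen-4-one
Product: 10 kwakhurin hydrate, 3-[2,4-dihydroxy-6-(3-hydroxy-3-methylbutyl)-5-methoxyphenyl]-7-hydroxy-4H-chromen-4-one
Conditions: H2 (1 atm), Pd/C (10 wt % Pd), EtOAc–MeOH, rt, stopped at 3 equiv H2
Reagents that add atoms: none
Why: Heterogeneous catalytic hydrogenation saturates the alkyne and hydrogenolyses the aryl benzyl ether in one operation, while the push-pull, trisubstituted and shielded C2=C3 bond of the isoflavone reacts much more slowly; no stereocentre is formed.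

**Compound list**
1 | 5-bromobenzene-1,3-diol (5-bromoresorcinol) | Oc1cc(O)cc(Br)c1 | starting material
2 | 3-(benzyloxy)-5-bromophenol | Oc1cc(Br)cc(OCc2ccccc2)c1 | intermediate
3 | 2-methylbut-3-yn-2-ol | C#CC(C)(C)O | starting material
4 | 3-(benzyloxy)-5-(3-hydroxy-3-methylbut-1-yn-1-yl)phenol | CC(C)(O)C#Cc1cc(O)cc(OCc2ccccc2)c1 | intermediate
5 | 3-(benzyloxy)-5-(3-hydroxy-3-methylbut-1-yn-1-yl)-4-methoxyphenol | COc1c(OCc2ccccc2)cc(O)cc1C#CC(C)(C)O | intermediate
6 | 3-(benzyloxy)-5-(3-hydroxy-3-methylbut-1-yn-1-yl)-4,4-dimethoxycyclohexa-2,5-dien-1-one | COC1(OC)C(OCc2ccccc2)=CC(=O)C=C1C#CC(C)(C)O | intermediate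
7 | 1-(2,4-dihydroxyphenyl)ethan-1-one (2,4-dihydroxyacetophenone) | CC(=O)c1ccc(O)cc1O | starting material
8 | (E)-1-(2,4-dihydroxyphenyl)-3-(dimethylamino)prop-2-en-1-one | CN(C)/C=C/C(=O)c1ccc(O)cc1O | intermediate
9 | 3-[4-(benzyloxy)-2-hydroxy-6-(3-hydroxy-3-methylbut-1-yn-1-yl)-5-methoxyphenyl]-7-hydroxy-4H-chromen-4-one | COc1c(OCc2ccccc2)cc(O)c(-c2coc3cc(O)ccc3c2=O)c1C#CC(C)(C)O | intermediate
10 | kwakhurin hydrate | COc1c(O)cc(O)c(-c2coc3cc(O)ccc3c2=O)c1CCC(C)(C)O | target

Total step count: 5. Longest linear sequence: 5 (1 → 2 → 4 → 6 → 9 → 10); 7 enters at step 4.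

**Steps most likely to fail**

Step 4 is the riskiest.
- The new ring B hydroxyl may close onto the aminomethine carbon faster than the ring A hydroxyl, giving a furan instead of the pyranone.
- Acid may cyclise 8 to 7-hydroxychromone before it couples, which is why 8 is used in excess.
- Traces of water would hydrolyse 6 to the quinone.

The fallback sets out from 6 (with 8 made as before) and comes back at 9. The coupling is run deliberately as a Nenitzescu-type benzofuran synthesis in glacial AcOH at rt, accepting furan closure. This gives [6-(benzyloxy)-4-(3-hydroxy-3-methylbut-1-yn-1-yl)-5-methoxy-1-benzofuran-3-yl](2,4-dihydroxyphenyl)methanone F1, which is isolated. It is then isomerised with p-TsOH·H2O (20 mol %) in MeCN at 40 °C. The ring A hydroxyl adds to furan C2 and the ring B phenol is expelled. This ring-opening and cyclisation of 3-(2-hydroxyaroyl)benzofurans to 2'-hydroxyisoflavones is a known reaction type. Here it is helped by relief of the peri strain between the 3-aroyl and 4-alkynyl groups.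

Step 3 is next. The first methoxylation may go partly ortho, and methanol may add to the alkynyl dienone. The yield of a double oxidation on a phenol deactivated by the alkynyl group is also uncertain. The fallback sets out from 2 and comes back at 6, with dearomatisation done before the alkyne is present. PhI(OAc)2 (2.2 equiv) in MeOH converts 2 into 3-(benzyloxy)-5-bromo-4,4-dimethoxycyclohexa-2,5-dien-1-one F2. Its beta-bromo dienone C–Br bond is then coupled with 3 at rt (PdCl2(PPh3)2, CuI, Et3N, THF) to give 6.

Step 5 is third. Over-reduction of C2=C3 to the isoflavanone, or hydrogenolysis of the propargylic/allylic C–O bond, may compete with the slow reduction of a hindered alkyne. The fallback sets out from 9 and comes back at 10, and splits the two tasks. Diimide (TsNHNH2, NaOAc, DME–H2O, reflux) saturates only the alkyne. It gives 3-[4-(benzyloxy)-2-hydroxy-6-(3-hydroxy-3-methylbutyl)-5-methoxyphenyl]-7-hydroxy-4H-chromen-4-one F3. Transfer hydrogenolysis (Pd/C, 1,4-cyclohexadiene, EtOH, rt) then removes only the benzyl group.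

**Further compounds**
F1 | step 4 | [6-(benzyloxy)-4-(3-hydroxy-3-methylbut-1-yn-1-yl)-5-methoxy-1-benzofuran-3-yl](2,4-dihydroxyphenyl)methanone | COc1c(OCc2ccccc2)cc2occ(C(=O)c3ccc(O)cc3O)c2c1C#CC(C)(C)O
F2 | step 3 | 3-(benzyloxy)-5-bromo-4,4-dimethoxycyclohexa-2,5-dien-1-one | COC1(OC)C(OCc2ccccc2)=CC(=O)C=C1Br
F3 | step 5 | 3-[4-(benzyloxy)-2-hydroxy-6-(3-hydroxy-3-methylbutyl)-5-methoxyphenyl]-7-hydroxy-4H-chromen-4-one | COc1c(OCc2ccccc2)cc(O)c(-c2coc3cc(O)ccc3c2=O)c1CCC(C)(C)O
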